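Numbering follows the germacranolides: C1 ketone, C2=C3 (C3 is the enol ether carbon), C4=C5 (Z), C6 (lactone oxygen), C7, C8 (angelate), C9, C10 (quaternary, carries the ring oxygen), C11=C13, C12 lactone carbonyl.
Retrosynthetic cuts, in order: the C8–O acyl bond; O–C12 and C6–C7 (lactone and ten-membered carbocycle, from a C6 enal and a C13 allylic bromide); C7–C11 (acrylate); the furanone O–C3 bond, taken back to an oxirane on C10–C1 next to a C2≡C3 alkyne; C1–C2 (acetylide plus lactone carbonyl).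
Enabling feature: in the furanone ring O–C10–C1(=O)–C2=C3 the ketone C1 sits between the oxygen-bearing quaternary C10 and the enol ether. O–C10–C1 can therefore be carried as an oxirane whose C1 is a ketal carbon, tied through the C8 oxygen (1,4 to C1) into a temporary 4,5-dihydrofuran ring; ionisation at C1 and closure of the same oxygen on C3 enlarge the three-membered ring to the five-membered one.
Forward order: γ-lactone 3 (C7–C10 and C1) → methylation → alkynyl ketone → temporary dihydrofuran ring → oxirane → furanone ring by ring expansion (the temporary ring opens and frees O8) → acrylate arm on C7 → ten-membered ring by C6–C7 allylation → lactone → angelate.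
Stereochemistry: C8 from the (S)-lactone; C10 by epoxidation anti to the C8 substituent on the temporary ring; C6 and C7 in the ring-closing allylation under the influence of C8 and the ring; both Z-alkenes are bought in (1 and angelic acid 22).

Key step: step 6

Remark: 5 and 7 are used as mixtures at C10 (the trans lactone is drawn for 5); this centre is planar in 8 and is set only in step 5.

Step 1
Reactants: 1 (Z)-3-methylpent-2-en-4-yn-1-ol
Product: 2 (Z)-tert-butyldimethyl[(3-methylpent-2-en-4-yn-1-yl)oxy]silane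
Conditions: TBSCl, imidazole, CH2Cl2, 0 °C → rt
Reagents that add atoms: tert-butyldimethylsilyl chloride, CC(C)(C)[Si](C)(C)Cl
Why: Silyl ether formation on a primary alcohol; the bulky silyl ether tolerates the acetylide chemistry and later keeps the C6 oxygen from adding to the alkyne.

Step 2
Reactants: 3 (S)-5-[(trityloxy)methyl]dihydrofuran-2(3H)-one
Product: 5 (3R,5S)-3-methyl-5-[(trityloxy)methyl]dihydrofuran-2(3H)-one, via lithium enolate 4 (not isolated)
Conditions: LiN(iPr)2, THF, −78 °C; then MeI, −78 → −40 °C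
Reagents that add atoms: iodomethane, CI
Why: Lactone enolate alkylation, in which the methyl group should enter anti to the trityloxymethyl group (trans lactone); the configuration at this carbon (C10) is of no consequence because it becomes sp2 in step 4.

Step 3
Reactants: 2 (Z)-tert-butyldimethyl[(3-methylpent-2-en-4-yn-1-yl)oxy]silane; 5 (3R,5S)-3-methyl-5-[(trityloxy)methyl]dihydrofuran-2(3H)-one
Product: 7 (2S,8Z)-10-[(tert-butyldimethylsilyl)oxy]-2-hydroxy-4,8-dimethyl-1-(trityloxy)dec-8-en-6-yn-5-one (C4 epimers, in equilibrium with its cyclic hemiketal), via lithium acetylide 6 (not isolated)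
Conditions: 2, n-BuLi, THF, −78 °C; then 5, −78 → −40 °C; aq. NH4Cl
Reagents that add atoms: none
Why: Addition of a lithium acetylide to a lactone carbonyl forms C1–C2 and stops at the ketone level because the lithium lactolate persists at low temperature; C8 is untouched.

Step 4
Reactants: 7 (2S,8Z)-10-[(tert-butyldimethylsilyl)oxy]-2-hydroxy-4,8-dimethyl-1-(trityloxy)dec-8-en-6-yn-5-one
Product: 8 tert-butyldimethyl{[(Z)-3-methyl-5-{(5S)-3-methyl-5-[(trityloxy)methyl]-4,5-dihydrofuran-2-yl}pent-2-en-4-yn-1-yl]oxy}silane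
Conditions: CSA (10 mol %), 4 Å molecular sieves, CH2Cl2, 0 °C → rt; Et3N quench
Reagents that add atoms: none
Why: Acid-catalysed cyclodehydration of a γ-hydroxy ketone to a 4,5-dihydrofuran (hemiketal formation, then loss of water toward C10, the only α-carbon that carries hydrogen), driven by removal of water and by conjugation of the new enol ether with the alkyne.

Step 5
Reactants: 8 tert-butyldimethyl{[(Z)-3-methyl-5-{(5S)-3-methyl-5-[(trityloxy)methyl]-4,5-dihydrofuran-2-yl}pent-2-en-4-yn-1-yl]oxy}silane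
Product: 9 (1R,3S,5R)-1-[(Z)-5-[(tert-butyldimethylsilyl)oxy]-3-methylpent-3-en-1-yn-1-yl]-5-methyl-3-[(trityloxy)methyl]-2,6-dioxabicyclo[3.1.0]hexane (oxirane oxygen anti to the trityloxymethyl group)
Conditions: DMDO (1.05 equiv, acetone solution), CH2Cl2, −78 → −20 °C; volatiles removed at 0 °C, crude used at once
Reagents that add atoms: dimethyldioxirane, CC1(C)OO1
Why: Dioxirane epoxidation of a cyclic enol ether (as for glycals), the most electron-rich π-bond of 8; oxygen should be delivered to the face of the five-membered ring anti to the trityloxymethyl group on C8, which sets C10 as R (C1 follows from the cis ring fusion).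

Step 6
Reactants: 9 (1R,3S,5R)-1-[(Z)-5-[(tert-butyldimethylsilyl)oxy]-3-methylpent-3-en-1-yn-1-yl]-5-methyl-3-[(trityloxy)methyl]-2,6-dioxabicyclo[3.1.0]hexane
Product: 10 (R)-5-[(Z)-4-[(tert-butyldimethylsilyl)oxy]but-2-en-2-yl]-2-[(S)-2-hydroxy-3-(trityloxy)propyl]-2-methylfuran-3(2H)-one
Conditions: Ph3PAuNTf2 (5 mol %), H2O (3 equiv), THF, −20 °C → rt
Reagents that add atoms: water, O
Why: Proposed new method: the cationic gold complex and the ring oxygen O8 together ionise the oxirane at its ketal carbon (C1–O is cleaved, never C10–O), the oxirane oxygen that stays on C10 then adds anti to the gold-activated alkyne at C3, and protodeauration followed by hydrolysis of the C1 oxocarbenium ion by water gives the C1 ketone and frees the C8 hydroxyl, so that the three-membered ring O–C10–C1 grows by C2 and C3 into the furanone. The closest known reaction types are the gold-catalysed ring expansion of 2-alkynyl oxiranes to furans, the Rubottom-type opening of enol ether oxiranes to α-oxy ketones and the gold-catalysed cyclisation of α′-hydroxy ynones to furan-3(2H)-ones; new is their merger on a 2-alkoxy-2-alkynyl oxirane, where the alkoxy group on C1 turns the furan product into a furan-3(2H)-one. The furanone ring closes in the 5-endo-dig mode. No new stereocentre is formed: C10 keeps the configuration set in step 5 because its C–O bond is not touched, and the C1 centre is lost as the ketone. The step needs regioselective C1–O cleavage, secured by oxocarbenium stabilisation from O8, and attack on C3 by the C10 oxygen only, secured by the bulky, non-nucleophilic silyl ether on C6 and by 5-endo closure being faster than the 7-endo closure open to the C8 hydroxyl.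

Step 7
Reactants: 10 (R)-5-[(Z)-4-[(tert-butyldimethylsilyl)oxy]but-2-en-2-yl]-2-[(S)-2-hydroxy-3-(trityloxy)propyl]-2-methylfuran-3(2H)-one
Product: 11 (R)-5-[(Z)-4-[(tert-butyldimethylsilyl)oxy]but-2-en-2-yl]-2-[(S)-2-[(tert-butyldimethylsilyl)oxy]-3-(trityloxy)propyl]-2-methylfuran-3(2H)-one
Conditions: TBSCl, imidazole, DMAP (cat.), DMF, rt
Reagents that add atoms: tert-butyldimethylsilyl chloride, CC(C)(C)[Si](C)(C)Cl
Why: Silylation of the secondary C8 alcohol, which gives the poor leaving group that is wanted next to the allylmetal of step 14.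

Step 8
Reactants: 11 (R)-5-[(Z)-4-[(tert-butyldimethylsilyl)oxy]but-2-en-2-yl]-2-[(S)-2-[(tert-butyldimethylsilyl)oxy]-3-(trityloxy)propyl]-2-methylfuran-3(2H)-one
Product: 12 (R)-5-[(Z)-4-[(tert-butyldimethylsilyl)oxy]but-2-en-2-yl]-2-[(S)-2-[(tert-butyldimethylsilyl)oxy]-3-hydroxypropyl]-2-methylfuran-3(2H)-one
Conditions: ZnBr2, CH2Cl2/MeOH (10:1), 0 °C → rt
Reagents that add atoms: none
Why: Lewis-acid detritylation (ionisation to the trityl cation, captured by methanol), selective for the trityl ether over both silyl ethers.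

Step 9
Reactants: 12 (R)-5-[(Z)-4-[(tert-butyldimethylsilyl)oxy]but-2-en-2-yl]-2-[(S)-2-[(tert-butyldimethylsilyl)oxy]-3-hydroxypropyl]-2-methylfuran-3(2H)-one
Product: 13 (S)-2-[(tert-butyldimethylsilyl)oxy]-3-{(R)-5-[(Z)-4-[(tert-butyldimethylsilyl)oxy]but-2-en-2-yl]-2-methyl-3-oxo-2,3-dihydrofuran-2-yl}propanal
Conditions: Dess–Martin periodinane, CH2Cl2, 0 °C → rt
Reagents that add atoms: none
Why: Dess–Martin oxidation of the primary alcohol to the α-silyloxy aldehyde under conditions that should not epimerise C8.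

Step 10
Reactants: 13 (S)-2-[(tert-butyldimethylsilyl)oxy]-3-{(R)-5-[(Z)-4-[(tert-butyldimethylsilyl)oxy]but-2-en-2-yl]-2-methyl-3-oxo-2,3-dihydrofuran-2-yl}propanal; 14 methyl acrylate
Product: 15 methyl (4S)-4-[(tert-butyldimethylsilyl)oxy]-5-{(R)-5-[(Z)-4-[(tert-butyldimethylsilyl)oxy]but-2-en-2-yl]-2-methyl-3-oxo-2,3-dihydrofuran-2-yl}-3-hydroxy-2-methylidenepentanoate (C3 epimers)
Conditions: methyl acrylate (10 equiv), DABCO (1 equiv), MeOH (2 equiv), rt
Reagents that add atoms: none
Why: Morita–Baylis–Hillman reaction forms C7–C11; the new carbinol centre at C7 arises unselectively and is removed in step 11.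

Step 11
Reactants: 15 methyl (4S)-4-[(tert-butyldimethylsilyl)oxy]-5-{(R)-5-[(Z)-4-[(tert-butyldimethylsilyl)oxy]but-2-en-2-yl]-2-methyl-3-oxo-2,3-dihydrofuran-2-yl}-3-hydroxy-2-methylidenepentanoate
Product: 16 methyl (Z,4S)-2-(bromomethyl)-4-[(tert-butyldimethylsilyl)oxy]-5-{(R)-5-[(Z)-4-[(tert-butyldimethylsilyl)oxy]but-2-en-2-yl]-2-methyl-3-oxo-2,3-dihydrofuran-2-yl}pent-2-enoate
Conditions: NBS, Me2S, CH2Cl2, −20 °C → rt
Reagents that add atoms: N-bromosuccinimide, BrN1C(=O)CCC1=O
Why: Corey–Kim-type activation of the allylic alcohol and SN2′ displacement by bromide should give the conjugated (Z)-2-(bromomethyl)alk-2-enoate (C8 cis to CH2Br) and erase the C7 carbinol centre.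

Step 12
Reactants: 16 methyl (Z,4S)-2-(bromomethyl)-4-[(tert-butyldimethylsilyl)oxy]-5-{(R)-5-[(Z)-4-[(tert-butyldimethylsilyl)oxy]but-2-en-2-yl]-2-methyl-3-oxo-2,3-dihydrofuran-2-yl}pent-2-enoate
Product: 17 methyl (Z,4S)-2-(bromomethyl)-4-[(tert-butyldimethylsilyl)oxy]-5-{(R)-5-[(Z)-4-hydroxybut-2-en-2-yl]-2-methyl-3-oxo-2,3-dihydrofuran-2-yl}pent-2-enoate
Conditions: CSA (20 mol %), MeOH/CH2Cl2 (1:1), 0 °C
Reagents that add atoms: none
Why: Acid-catalysed methanolysis should remove the primary allylic silyl ether much faster than the hindered secondary one on C8.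

Step 13
Reactants: 17 methyl (Z,4S)-2-(bromomethyl)-4-[(tert-butyldimethylsilyl)oxy]-5-{(R)-5-[(Z)-4-hydroxybut-2-en-2-yl]-2-methyl-3-oxo-2,3-dihydrofuran-2-yl}pent-2-enoate
Product: 18 methyl (Z,4S)-2-(bromomethyl)-4-[(tert-butyldimethylsilyl)oxy]-5-{(R)-2-methyl-3-oxo-5-[(Z)-4-oxobut-2-en-2-yl]-2,3-dihydrofuran-2-yl}pent-2-enoate
Conditions: Dess–Martin periodinane, CH2Cl2, 0 °C; used at once
Reagents that add atoms: none
Why: Dess–Martin oxidation of the (Z)-allylic alcohol to the (Z)-enal under mild conditions that should not isomerise the alkene.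

Step 14
Reactants: 18 methyl (Z,4S)-2-(bromomethyl)-4-[(tert-butyldimethylsilyl)oxy]-5-{(R)-2-methyl-3-oxo-5-[(Z)-4-oxobut-2-en-2-yl]-2,3-dihydrofuran-2-yl}pent-2-enoate
Product: 20 8-O-(tert-butyldimethylsilyl)-8-desangeloyllychnopholide (tricyclic lactone, configured at C6, C7, C8 and C10 as in 24), via hydroxy ester 19 (not isolated)
Conditions: CrCl2 (8 equiv), THF, rt, slow addition (final 2 mM); then p-TsOH·H2O (cat.), CH2Cl2, rt
Reagents that add atoms: none
Why: Intramolecular Nozaki–Hiyama–Kishi (Barbier-type) allylation, in which the allylchromium from the (Z)-allylic bromide adds through its γ-carbon C7 to the C6 aldehyde and closes the ten-membered carbocycle; the transition state, constrained by the furanone and the (Z)-alkene and biased by the C8 silyloxy centre, should place H6 and H7 anti, and acid then closes the trans-fused α-methylene γ-lactone with loss of methanol.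

Step 15
Reactants: 20 8-O-(tert-butyldimethylsilyl)-8-desangeloyllychnopholide
Product: 21 8-desangeloyllychnopholide (the free C8 alcohol, 6R,7R,8S,10R)
Conditions: HF·pyridine, THF, 0 °C → rt
Reagents that add atoms: none
Why: Fluoride cleavage of the secondary silyl ether under buffered acidic conditions that should leave the α-methylene lactone and the furanone intact.

Step 16
Reactants: 21 8-desangeloyllychnopholide; 22 angelic acid [(Z)-2-methylbut-2-enoic acid]
Product: 24 lychnopholide, via mixed anhydride 23 (not isolated)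
Conditions: 22, 2,4,6-trichlorobenzoyl chloride, Et3N, toluene, rt; then 21, toluene, 70 °C
Reagents that add atoms: none
Why: Yamaguchi esterification through the mixed anhydride, run without a nucleophilic catalyst so that the (Z)-angelate should not isomerise to the tiglate.

Compound list
1 | (Z)-3-methylpent-2-en-4-yn-1-ol | C#C/C(C)=C\CO | starting material
2 | (Z)-tert-butyldimethyl[(3-methylpent-2-en-4-yn-1-yl)oxy]silane | C#C/C(C)=C\CO[Si](C)(C)C(C)(C)C | intermediate
3 | (S)-5-[(trityloxy)methyl]dihydrofuran-2(3H)-one | O=C1CC[C@@H](COC(c2ccccc2)(c2ccccc2)c2ccccc2)O1 | starting material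
4 | lithium enolate of 3 | [Li]OC1=CC[C@@H](COC(c2ccccc2)(c2ccccc2)c2ccccc2)O1 | intermediate (not isolated)
5 | (3R,5S)-3-methyl-5-[(trityloxy)methyl]dihydrofuran-2(3H)-one (trans) | O=C1[C@H](C)C[C@@H](COC(c2ccccc2)(c2ccccc2)c2ccccc2)O1 | intermediate
6 | lithium acetylide of 2 | [Li]C#C/C(C)=C\CO[Si](C)(C)C(C)(C)C | intermediate (not isolated)
7 | (2S,8Z)-10-[(tert-butyldimethylsilyl)oxy]-2-hydroxy-4,8-dimethyl-1-(trityloxy)dec-8-en-6-yn-5-one (C4 epimers) | O=C(C#C/C(C)=C\CO[Si](C)(C)C(C)(C)C)C(C)C[C@H](O)COC(c1ccccc1)(c1ccccc1)c1ccccc1 | intermediate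
8 | tert-butyldimethyl{[(Z)-3-methyl-5-{(5S)-3-methyl-5-[(trityloxy)methyl]-4,5-dihydrofuran-2-yl}pent-2-en-4-yn-1-yl]oxy}silane | CC1=C(C#C/C(C)=C\CO[Si](C)(C)C(C)(C)C)O[C@H](COC(c2ccccc2)(c2ccccc2)c2ccccc2)C1 | intermediate
9 | (1R,3S,5R)-1-[(Z)-5-[(tert-butyldimethylsilyl)oxy]-3-methylpent-3-en-1-yn-1-yl]-5-methyl-3-[(trityloxy)methyl]-2,6-dioxabicyclo[3.1.0]hexane | C[C@@]12C[C@@H](COC(c3ccccc3)(c3ccccc3)c3ccccc3)O[C@]1(C#C/C(C)=C\CO[Si](C)(C)C(C)(C)C)O2 | intermediate
10 | (R)-5-[(Z)-4-[(tert-butyldimethylsilyl)oxy]but-2-en-2-yl]-2-[(S)-2-hydroxy-3-(trityloxy)propyl]-2-methylfuran-3(2H)-one | CC(C)(C)[Si](C)(C)OC/C=C(/C)C1=CC(=O)[C@@](C)(C[C@H](O)COC(c2ccccc2)(c2ccccc2)c2ccccc2)O1 | intermediate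
11 | C8 tert-butyldimethylsilyl ether of 10 | CC(C)(C)[Si](C)(C)OC/C=C(/C)C1=CC(=O)[C@@](C)(C[C@H](O[Si](C)(C)C(C)(C)C)COC(c2ccccc2)(c2ccccc2)c2ccccc2)O1 | intermediate
12 | (R)-5-[(Z)-4-[(tert-butyldimethylsilyl)oxy]but-2-en-2-yl]-2-[(S)-2-[(tert-butyldimethylsilyl)oxy]-3-hydroxypropyl]-2-methylfuran-3(2H)-one | CC(C)(C)[Si](C)(C)OC/C=C(/C)C1=CC(=O)[C@@](C)(C[C@H](O[Si](C)(C)C(C)(C)C)CO)O1 | intermediate
13 | (S)-2-[(tert-butyldimethylsilyl)oxy]-3-{(R)-5-[(Z)-4-[(tert-butyldimethylsilyl)oxy]but-2-en-2-yl]-2-methyl-3-oxo-2,3-dihydrofuran-2-yl}propanal | CC(C)(C)[Si](C)(C)OC/C=C(/C)C1=CC(=O)[C@@](C)(C[C@H](O[Si](C)(C)C(C)(C)C)C=O)O1 | intermediate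
14 | methyl acrylate | C=CC(=O)OC | starting material
15 | methyl (4S)-4-[(tert-butyldimethylsilyl)oxy]-5-{(R)-5-[(Z)-4-[(tert-butyldimethylsilyl)oxy]but-2-en-2-yl]-2-methyl-3-oxo-2,3-dihydrofuran-2-yl}-3-hydroxy-2-methylidenepentanoate (C3 epimers) | CC(C)(C)[Si](C)(C)OC/C=C(/C)C1=CC(=O)[C@@](C)(C[C@H](O[Si](C)(C)C(C)(C)C)C(O)C(=C)C(=O)OC)O1 | intermediate
16 | methyl (Z,4S)-2-(bromomethyl)-4-[(tert-butyldimethylsilyl)oxy]-5-{(R)-5-[(Z)-4-[(tert-butyldimethylsilyl)oxy]but-2-en-2-yl]-2-methyl-3-oxo-2,3-dihydrofuran-2-yl}pent-2-enoate | CC(C)(C)[Si](C)(C)OC/C=C(/C)C1=CC(=O)[C@@](C)(C[C@H](O[Si](C)(C)C(C)(C)C)/C=C(\CBr)C(=O)OC)O1 | intermediate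
17 | methyl (Z,4S)-2-(bromomethyl)-4-[(tert-butyldimethylsilyl)oxy]-5-{(R)-5-[(Z)-4-hydroxybut-2-en-2-yl]-2-methyl-3-oxo-2,3-dihydrofuran-2-yl}pent-2-enoate | OC/C=C(/C)C1=CC(=O)[C@@](C)(C[C@H](O[Si](C)(C)C(C)(C)C)/C=C(\CBr)C(=O)OC)O1 | intermediate
18 | methyl (Z,4S)-2-(bromomethyl)-4-[(tert-butyldimethylsilyl)oxy]-5-{(R)-2-methyl-3-oxo-5-[(Z)-4-oxobut-2-en-2-yl]-2,3-dihydrofuran-2-yl}pent-2-enoate | O=C/C=C(/C)C1=CC(=O)[C@@](C)(C[C@H](O[Si](C)(C)C(C)(C)C)/C=C(\CBr)C(=O)OC)O1 | intermediate
19 | methyl 2-[8-[(tert-butyldimethylsilyl)oxy]-6-hydroxy-4,10-dimethyl-1-oxo-3,10-epoxycyclodeca-2,4-dien-7-yl]acrylate (germacrane numbering, 4Z, configured at C6, C7, C8, C10 as in 24) | COC(=O)C(=C)[C@H]1[C@H](O)/C=C(/C)C2=CC(=O)[C@@](C)(C[C@@H]1O[Si](C)(C)C(C)(C)C)O2 | intermediate (not isolated)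
20 | 8-O-(tert-butyldimethylsilyl)-8-desangeloyllychnopholide | C=C1C(=O)O[C@@H]2/C=C(/C)C3=CC(=O)[C@@](C)(C[C@H](O[Si](C)(C)C(C)(C)C)[C@@H]12)O3 | intermediate
21 | 8-desangeloyllychnopholide (6R,7R,8S,10R) | C=C1C(=O)O[C@@H]2/C=C(/C)C3=CC(=O)[C@@](C)(C[C@H](O)[C@@H]12)O3 | intermediate
22 | angelic acid [(Z)-2-methylbut-2-enoic acid] | C/C=C(/C)C(=O)O | starting material
23 | angelic 2,4,6-trichlorobenzoic anhydride | C/C=C(/C)C(=O)OC(=O)c1c(Cl)cc(Cl)cc1Cl | intermediate (not isolated)
24 | lychnopholide | C=C1C(=O)O[C@@H]2/C=C(/C)C3=CC(=O)[C@@](C)(C[C@H](OC(=O)/C(C)=C\C)[C@@H]12)O3 | target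

Total step count: 16. Longest linear sequence: 15 steps (3 → 24, steps 2 to 16); step 1 is a one-step side branch.

Steps most likely to fail

Step 6 (ring expansion). The oxirane may open without the C10 oxygen closing on C3: hydration of the alkyne, a pinacol-type shift toward the C1 cation, or capture of the gold intermediate by other oxygens. The fallback separates the two events with known chemistry and sets out from 9. Hydrolysis of the ketal oxirane in THF/water with a trace of AcOH (as for 1,2-anhydro sugars) gives the open-chain (2S,4R,8Z)-2,4-dihydroxy ynone F1. Et2NH in EtOH then adds to C3 to give the β-(diethylamino) enone F2, which on acidification with aqueous AcOH closes by addition–elimination, the classical amine route from α′-hydroxy ynones to furan-3(2H)-ones. The route is rejoined at 10.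

Step 5 (epoxidation). Facial selectivity of oxygen transfer may be poor, because the only controlling group sits on the ring carbon opposite the double bond; the C10 epimer would then be carried on. The fallback makes the C10–O bond on the lactone enolate, where attack anti to the trityloxymethyl group is well established for this ring, and sets out from 5. KN(SiMe3)2 in THF at −78 °C followed by 2-(phenylsulfonyl)-3-phenyloxaziridine gives the (3R,5S)-3-hydroxy-3-methyl lactone F3. TMSCl and imidazole give its trimethylsilyl ether F4, and addition of acetylide 6 as in step 3 gives the α-silyloxy ynone F5. Ph3PAuNTf2 in THF/MeOH removes the trimethylsilyl group and closes the furanone by the known 5-endo-dig cyclisation of an α′-hydroxy ynone. The route is rejoined at 10, so steps 3 to 6 are bypassed.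

Step 14 (ring closure). Control of the C6/C7 configuration may be poor: the acyclic preference of (Z)-2-(alkoxycarbonyl)allyl metals is the syn adduct, which here means the 6-epimeric, cis-fused lactone. Reductive 1,4-elimination of the C8 silyloxy group and oligomerisation are further drains. The fallback accepts the wrong C6 configuration and inverts it, and sets out from 18. Under the conditions of step 14 the 6-epimer lactonises to the cis-fused lactone F6. LiOH in THF/H2O at 0 °C opens it to the 6-epi hydroxy acid F7, and Mitsunobu lactonisation (PPh3, DIAD, THF, high dilution) closes the lactone with inversion at C6. The route is rejoined at 20.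

Further compounds
F1 | step 6 | (2S,4R,8Z)-10-[(tert-butyldimethylsilyl)oxy]-2,4-dihydroxy-4,8-dimethyl-1-(trityloxy)dec-8-en-6-yn-5-one | O=C(C#C/C(C)=C\CO[Si](C)(C)C(C)(C)C)[C@](C)(O)C[C@H](O)COC(c1ccccc1)(c1ccccc1)c1ccccc1
F2 | step 6 | (2S,4R,8Z)-10-[(tert-butyldimethylsilyl)oxy]-7-(diethylamino)-2,4-dihydroxy-4,8-dimethyl-1-(trityloxy)deca-6,8-dien-5-one | CCN(CC)C(=CC(=O)[C@](C)(O)C[C@H](O)COC(c1ccccc1)(c1ccccc1)c1ccccc1)/C(C)=C\CO[Si](C)(C)C(C)(C)C
F3 | step 5 | (3R,5S)-3-hydroxy-3-methyl-5-[(trityloxy)methyl]dihydrofuran-2(3H)-one | O=C1[C@](C)(O)C[C@@H](COC(c2ccccc2)(c2ccccc2)c2ccccc2)O1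
F4 | step 5 | (3R,5S)-3-methyl-3-[(trimethylsilyl)oxy]-5-[(trityloxy)methyl]dihydrofuran-2(3H)-one | O=C1[C@](C)(O[Si](C)(C)C)C[C@@H](COC(c2ccccc2)(c2ccccc2)c2ccccc2)O1
F5 | step 5 | (2S,4R,8Z)-10-[(tert-butyldimethylsilyl)oxy]-2-hydroxy-4,8-dimethyl-4-[(trimethylsilyl)oxy]-1-(trityloxy)dec-8-en-6-yn-5-one | O=C(C#C/C(C)=C\CO[Si](C)(C)C(C)(C)C)[C@](C)(O[Si](C)(C)C)C[C@H](O)COC(c1ccccc1)(c1ccccc1)c1ccccc1
F6 | step 14 | 6-epi-8-O-(tert-butyldimethylsilyl)-8-desangeloyllychnopholide (cis-fused lactone) | C=C1C(=O)O[C@H]2/C=C(/C)C3=CC(=O)[C@@](C)(C[C@H](O[Si](C)(C)C(C)(C)C)[C@@H]12)O3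
F7 | step 14 | 2-[8-[(tert-butyldimethylsilyl)oxy]-6-hydroxy-4,10-dimethyl-1-oxo-3,10-epoxycyclodeca-2,4-dien-7-yl]acrylic acid, 6-epimer of the acid of 19 | OC(=O)C(=C)[C@H]1[C@@H](O)/C=C(/C)C2=CC(=O)[C@@](C)(C[C@@H]1O[Si](C)(C)C(C)(C)C)O2
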